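Z.E has two ways out, ring closure to X or capture by a second Z, and I compared their rates across the flasks.

    Z + E → Z.E (k1 = 2.10 M⁻¹ min⁻¹)
    Z.E → X (k2 = 0.0345 min⁻¹)
    Z + Z.E → Z.Z.E (k3 = 0.0373 M⁻¹ min⁻¹)
    D ⇌ E, rate k4*(csat - [E]) (k4 = 0.0629 min⁻¹, csat = 200 mM)
    2 Z → Q (k5 = 7.39 × 10⁻⁵ M⁻¹ min⁻¹)
    J ⇌ X, rate k6*(cs6 - [X]) while solid is left; crystals form when [X] > cs6 (cs6 = 0.23 M, k6 = 14.0 min⁻¹)

| setting | Tuesday's | Wednesday's | Friday's |
|---|---|---|---|
| Z | 0.20 M | 0.60 M | 2.0 M |
| D | 200 mM (held) | 200 mM (held) | 200 mM (held) |
| time | 4.0 h | 4.0 h | 4.0 h |

- share of X in all that became X or Z.Z.E for Tuesday's, Wednesday's, Friday's, in this order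
- the course of these numbers from the first flask to the last (falls all the way / rises, then falls / rises all the way / falls, then rises / hardly changes)

- in percentages every species weighs as the Z in it: one Z.Z.E or Q counts as two
- for X the J are counted in
- a doubled species enters its step squared and goes two at a time
- as a solid, counted per litre of solution: J
- at the start none of E is dissolved
- "hardly changes" means that all values lie within two and a half points (for a concentration: within two and a half percent of the largest)
- run time (Tuesday's): 4.0 h

I called the [Z] at which those two rates are equal the crossing concentration: the constant of ring closure over the constant of capture, 0.925 M. Tuesday's charge stood below it, and Friday's stood above it. At Tuesday's charge Z took up E faster than the gas supplied it, so gas transfer paced the making of Z.E. Z.E therefore formed at about F, 0.0126 M min⁻¹.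

I reckoned the share of X two ways. The steady way held Z.E at the balance of its making and loss. Each capture costs a further Z, so with u as the charge over the crossing concentration, integrating over falling [Z] gave a share of ln(1 + 2u)/(2u). The pile-up way let Z.E accumulate without ring closure while [Z] fell in a straight line at F. The share lost to Z.Z.E was then the capture constant times the charge squared, over 3F.

For Wednesday's the two gave 64.1% and 64.4%, so they met. But both hold Z.E too high while Z remains, so I read that figure as low. For Tuesday's they parted, at 83.1% and 96.0%. The feed time, charge over F, was 15.9 min, shorter than the life of Z.E by ring closure, 29.0 min. So the steady way cheated there, and I kept 96.0%. For Friday's the pile-up way lost 395% of the charge, more than there was. The feed time of 159 min was longer than that life, so I kept the steady 38.7%.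

The forecast gave 95.5%, 82% and 46%, with the course falls all the way, “allowing for the lag in Z.E build-up”. It lay close to my Tuesday's figure, but above mine for Wednesday's and Friday's.

The flasks gave 94.7%, 79.2% and 46.4%, and the course was falls all the way. In Friday's flask at 2.00 h, [Z] read 0.0698 M, below the crossing 0.925 M, and Z.E stood at 11.0% of the charge. By 4.00 h, X had gone from 32.0% to 45.8%, while Z.Z.E had gone from 52.5% to 52.8%. In Wednesday's flask at 2.00 h, Z read 0%, also below the crossing. By 4.00 h, X there had gone from 75.5% to 79.0%, while Z.Z.E stood at 20.8%.

(The numbers stand for no real mixture; what happens was integrated by code.)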